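**Retrosynthetic overview**
1. Numbering: C1 is the methyl-bearing fusion carbon, followed by C2, C3, C4 (isopropyl carbinol), C5 (fusion CH), C6 (CH–O-aroyl), C7, C8 (methyl carbinol), C9 (CHOH) and C10. Ring A is C1–C5 (five-membered), ring B is C1/C5–C10 (seven-membered), and β is the face of the C1 methyl group.
2. End game: free phenol ⇐ trans-diol by water attack at C8 of the 8α,9α-epoxide ⇐ α-face epoxidation of C8=C9 ⇐ O6 aroylation of the 4β,6α-diol (jaeschkeanadiol) ⇐ hydride delivered to C6 from O4 ⇐ shift of C7=C8 out of conjugation.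
3. Feature exploited: without ring A and its hydroxyls, ring B is a C6 ketone flanked by two identical CH=C(CH3) arms (C5=C1 and C7=C8) tied by C9–C10. This is achiral 3,6-dimethylcyclohepta-2,6-dienone. C2–C3–C4, with OH and isopropyl on C4, are the three ring carbons of 1-isopropylcyclopropanol.
4. Key disconnection: bonds C1–C2 and C4–C5 of ring A are made in one 3+2 operation (homoenolate conjugate addition, then aldol closure) that also breaks the symmetry. The untouched arm C7=C8 later supplies the C8/C9 diol.
5. Ring order: ring B first (one-carbon expansion of a six-membered enone), ring A second.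

Key step: step 6

Assumption: the antipode of ligand L* that gives the (8aS)-configured C1 of 13 has to be found by a screen (both antipodes are accessible), and the trans-fused aldol is taken to be the thermodynamic product of the reversible ring closure.

**Step 1**
Reactants: 1 3-methylcyclohex-2-en-1-one
Product: 2 (±)-3,6-dimethylcyclohex-2-en-1-one
Conditions: LDA (1.05 equiv), THF, −78 °C; MeI (1.2 equiv), −78 → 0 °C
Reagents that add atoms: iodomethane, CI
Why: Kinetic enolate alkylation: the hindered amide removes the α' proton at C6 of the enone faster than a γ proton and iodomethane alkylates that carbon; the new stereocentre is racemic and disappears in step 2.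

**Step 2**
Reactants: 2 (±)-3,6-dimethylcyclohex-2-en-1-one
Product: 3 1,4-dimethyl-2-(trimethylsilyloxy)cyclohexa-1,3-diene
Conditions: LDA (1.1 equiv), THF, −78 °C; TMSCl (1.3 equiv), −78 °C → rt
Reagents that add atoms: chlorotrimethylsilane, C[Si](C)(C)Cl
Why: Kinetic enol silylation: deprotonation again occurs on the α' side (now the methine), as is usual for 6-alkylcyclohex-2-enones, and O-silylation gives the cross-conjugated 2-silyloxydiene, which has no stereocentre.

**Step 3**
Reactants: 3 1,4-dimethyl-2-(trimethylsilyloxy)cyclohexa-1,3-diene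
Product: 4 (±)-3,6-dimethyl-1-(trimethylsilyloxy)bicyclo[4.1.0]hept-2-ene
Conditions: Zn–Cu couple (2 equiv), CH2I2 (1.3 equiv), Et2O, reflux; pyridine, filtration
Reagents that add atoms: diiodomethane, ICI
Why: Simmons–Smith cyclopropanation: the electrophilic zinc carbenoid selects the electron-rich silyl enol ether double bond of a 2-silyloxydiene over the alkyl-substituted one; the cis-fused product is racemic and both stereocentres are erased in step 4.

**Step 4**
Reactants: 4 (±)-3,6-dimethyl-1-(trimethylsilyloxy)bicyclo[4.1.0]hept-2-ene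
Product: 6 3,6-dimethylcyclohepta-2,6-dien-1-one, via chloro ketone 5 (not isolated)
Conditions: FeCl3 (2.2 equiv), DMF, 0 °C → rt; crude 5, NaOAc, MeOH, reflux
Reagents that add atoms: none
Why: FeCl3-mediated oxidative ring expansion of a silyloxycyclopropane: one-electron oxidation cleaves the internal cyclopropane bond to the tertiary β-keto radical, chlorine transfer gives 5, and acetate-induced dehydrochlorination puts the second double bond into conjugation to give the achiral dienone.

**Step 5**
Reactants: 7 methyl isobutyrate
Product: 8 1-(propan-2-yl)cyclopropan-1-ol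
Conditions: EtMgBr (2.4 equiv), Ti(OiPr)4 (15 mol %), Et2O, 0 °C → rt; aq NH4Cl
Reagents that add atoms: ethylmagnesium bromide, CC[Mg]Br
Why: Kulinkovich reaction: the titanacyclopropane formed from the Grignard reagent and the titanium alkoxide acts as a 1,2-dicarbanion on the ester carbonyl and closes the cyclopropanol; no stereocentre is formed.

**Step 6**
Reactants: 6 3,6-dimethylcyclohepta-2,6-dien-1-one; 8 1-(propan-2-yl)cyclopropan-1-ol
Product: 13 (3R,3aR,8aS)-3-hydroxy-6,8a-dimethyl-3-(propan-2-yl)-2,3,3a,7,8,8a-hexahydroazulen-4(1H)-one, via zinc bis(cyclopropanolate) 9 (not isolated), via bis(homoenolate)zinc 10 (not isolated), via zinc dienolate 11 (not isolated), via zinc aldolate 12 (not isolated)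
Conditions: 8 (2.1 equiv), Et2Zn (1.05 equiv), THF, 0 → 40 °C; Cu(OTf)2 (10 mol %), L* (12 mol %; enantiopure 4,5-diphenylimidazolinium salt with one N-mesityl group and one N-(2-sulfonatophenyl) arm), NaOtBu (12 mol %); 6 (1.0 equiv), −30 °C → rt; 40 °C (aldolate equilibration); AcOH, 0 °C
Reagents that add atoms: none
Why: Proposed new method: two molecules of 8 protonate Et2Zn to give alkoxide 9, strain release opens each cyclopropane to the carbonyl-chelated β-zincio ketone 10, one alkyl group passes to the monovalent NHC–copper centre and adds 1,4 to one enone arm of 6 (bond C1–C2), and the cross-conjugated zinc dienolate 11 attacks the pendant isopropyl ketone through C5 (bond C4–C5) to give aldolate 12. The closest known reaction types are NHC–copper-catalysed enantioselective conjugate addition of dialkylzincs to β-methyl cyclic enones, copper-mediated conjugate addition of ester zinc homoenolates, amino-alkoxide-zinc-catalysed conjugate addition of cyclopropanol-derived homoenolates to acyclic enones and cobalt-catalysed 3+2 annulation of cyclopropanols with alkynes; none of them joins a ketone homoenolate to a β,β-disubstituted cyclic dienone with aldol closure in the same flask. Ring A closes by a 5-(enolexo)-exo-trig aldol addition of Reformatsky type, a geometrically favoured mode. C1 is fixed by the chiral carbene on copper, which only has to distinguish the two enantiotopic terminus/face pairs of achiral 6 (C1 from one face equals C8 from the other); C4 is fixed by zinc bridging O6 and O4 in a closed transition state, which puts O4 cis to C6 and the isopropyl group cis to H5 on ring A; C5 is fixed thermodynamically, because kinetic closure on the tether-bearing face should give the cis fusion and only retro-aldol/re-aldol of 12, which resets C4 and C5 together, can lead to the trans-fused chelate. The step needs transfer of the homoenolate only (the 2:1 ratio of 8 to Et2Zn leaves no ethyl group on zinc), a single addition (11 is an inert dienolate, and after closure the only carbon ligand left sits on a sluggish alkylzinc alkoxide) and no loss of water from 12 (temperature held at or below 40 °C).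

**Step 7**
Reactants: 13 (3R,3aR,8aS)-3-hydroxy-6,8a-dimethyl-3-(propan-2-yl)-2,3,3a,7,8,8a-hexahydroazulen-4(1H)-one
Product: 14 O4-trimethylsilyl 6,8-dienol trimethylsilyl ether of 13 [C6(OTMS)=C7–C8(CH3)=C9; 4β-OTMS; 5α-H; 1β-CH3]
Conditions: TMSOTf (3.0 equiv), Et3N (5 equiv), CH2Cl2, 0 °C → rt
Reagents that add atoms: trimethylsilyl triflate, C[Si](C)(C)OS(=O)(=O)C(F)(F)F
Why: Soft enolisation with a silyl triflate and an amine: O4 is silylated first, which blocks retro-aldol cleavage of C4–C5, then the O-silylated enone loses the C9 proton in an E1-like, reversible manner (C5–H is shielded by two fully substituted neighbours) to give the more substituted endocyclic dienol ether in preference to the exocyclic one; no stereocentre is made or touched.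

**Step 8**
Reactants: 14 O4-trimethylsilyl 6,8-dienol trimethylsilyl ether of 13
Product: 17 (3R,3aR,8aR)-3-hydroxy-6,8a-dimethyl-3-(propan-2-yl)-2,3,3a,5,8,8a-hexahydroazulen-4(1H)-one, via lithium dienolate 15 (not isolated), via O4-TMS β,γ-enone 16 (not isolated)
Conditions: MeLi (1.05 equiv), THF, 0 °C; AcOH (3 equiv), THF, −78 °C; AcOH/THF/H2O (3:1:1), rt
Reagents that add atoms: none
Why: Regiospecific release of the extended lithium dienolate from the enol silyl ether with MeLi (the tertiary alkyl silyl ether is inert), deconjugative kinetic protonation at the α-carbon C7, and hydrolysis of the labile O4 silyl ether in aqueous acetic acid, a medium too weak to bring C8=C9 back into conjugation; C5 keeps its configuration because the ketone never meets a free base.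

**Step 9**
Reactants: 17 (3R,3aR,8aR)-3-hydroxy-6,8a-dimethyl-3-(propan-2-yl)-2,3,3a,5,8,8a-hexahydroazulen-4(1H)-one
Product: 18 jaeschkeanadiol, (3R,3aS,4S,8aR)-6,8a-dimethyl-3-(propan-2-yl)-1,2,3,3a,4,5,8,8a-octahydroazulene-3,4-diol
Conditions: Me4NBH(OAc)3 (5 equiv), MeCN/AcOH (1:1), −20 → 0 °C; aq sodium potassium tartrate
Reagents that add atoms: none
Why: Evans–Saksena hydroxyl-directed reduction: after exchange of an acetate for the β-oriented O4 the boron hydride is delivered through a six-membered transition state to the β face of C6=O, the face an external hydride would avoid because of the axial C1 methyl group, so that the 6α-alcohol (6S) results while the reagent leaves the alkene alone.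

**Step 10**
Reactants: 18 jaeschkeanadiol; 19 4-(benzyloxy)benzoic acid
Product: 20 (3R,3aS,4S,8aR)-3-hydroxy-6,8a-dimethyl-3-(propan-2-yl)-1,2,3,3a,4,5,8,8a-octahydroazulen-4-yl 4-(benzyloxy)benzoate (O-benzylferutinin)
Conditions: 19 (1.5 equiv), DCC (1.6 equiv), DMAP (0.3 equiv), CH2Cl2, rt
Reagents that add atoms: none
Why: Steglich esterification: only the secondary, equatorial O6 is acylated because the tertiary O4, flanked by isopropyl and C5, is inert under these conditions, and the benzyl ether prevents self-condensation of the phenolic acid; no stereocentre changes.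

**Step 11**
Reactants: 20 O-benzylferutinin
Product: 21 8α,9α-epoxide of 20
Conditions: mCPBA (1.2 equiv), NaHCO3, CH2Cl2, 0 °C
Reagents that add atoms: 3-chloroperbenzoic acid, O=C(OO)c1cccc(Cl)c1
Why: Prilezhaev epoxidation of the only alkene: the axial C1 methyl group covers the β face of C8=C9 while the 6α-ester is equatorial and points away from the α face, so oxygen should be delivered to the α face and set C8 (R) and C9 (S).

**Step 12**
Reactants: 21 8α,9α-epoxide of 20
Product: 22 (3R,3aS,4S,6S,7S,8aR)-3,6,7-trihydroxy-6,8a-dimethyl-3-(propan-2-yl)decahydroazulen-4-yl 4-(benzyloxy)benzoate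
Conditions: HClO4 (5 mol %), THF/H2O (3:1), 0 °C
Reagents that add atoms: water, O
Why: Acid-catalysed epoxide hydrolysis with borderline SN2 character: water attacks the protonated epoxide at tertiary C8 from the β face with inversion (8β-OH) and leaves the C9–O bond intact (9α-OH), β approach to C9 being hindered by the syn-axial C1 methyl group and O4 being unable to compete because the trans fusion keeps C4 equatorial on ring B and out of reach of C8.

**Step 13**
Reactants: 22 benzyl-protected triol ester
Product: 23 (3R,3aS,4S,6S,7S,8aR)-3,6,7-trihydroxy-6,8a-dimethyl-3-(propan-2-yl)decahydroazulen-4-yl 4-hydroxybenzoate (target)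
Conditions: H2 (1 atm), Pd/C, EtOAc, rt
Reagents that add atoms: none
Why: Hydrogenolysis of an aryl benzyl ether under neutral conditions: no alkene or other reducible group remains, and the aryl ester and the three hydroxyl groups are inert, so no stereocentre is affected.

**Compound list**
1 | 3-methylcyclohex-2-en-1-one | CC1=CC(=O)CCC1 | starting material
2 | (±)-3,6-dimethylcyclohex-2-en-1-one | CC1CCC(C)=CC1=O | intermediate
3 | 1,4-dimethyl-2-(trimethylsilyloxy)cyclohexa-1,3-diene | CC1=C(O[Si](C)(C)C)C=C(C)CC1 | intermediate
4 | (±)-3,6-dimethyl-1-(trimethylsilyloxy)bicyclo[4.1.0]hept-2-ene (racemic, cis-fused) | CC1=CC2(O[Si](C)(C)C)CC2(C)CC1 | intermediate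
5 | (±)-6-chloro-3,6-dimethylcyclohept-2-en-1-one | CC1=CC(=O)CC(C)(Cl)CC1 | intermediate
6 | 3,6-dimethylcyclohepta-2,6-dien-1-one | CC1=CC(=O)C=C(C)CC1 | intermediate
7 | methyl isobutyrate | COC(=O)C(C)C | starting material
8 | 1-(propan-2-yl)cyclopropan-1-ol | CC(C)C1(O)CC1 | intermediate
9 | zinc bis[1-(propan-2-yl)cyclopropan-1-olate] | CC(C)C1(CC1)O[Zn]OC1(CC1)C(C)C | intermediate
10 | bis(4-methyl-3-oxopentyl)zinc | CC(C)C(=O)CC[Zn]CCC(=O)C(C)C | intermediate
11 | (4-methyl-3-oxopentyl)zinc dienolate of (S)-3,6-dimethyl-6-(4-methyl-3-oxopentyl)cyclohept-2-en-1-one (C5=C6 enolate) | CC(C)C(=O)CC[C@]1(C)CCC(C)=CC(O[Zn]CCC(=O)C(C)C)=C1 | intermediate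
12 | (4-methyl-3-oxopentyl)zinc O4-alkoxide of 13 | CC(C)[C@]1(O[Zn]CCC(=O)C(C)C)CC[C@]2(C)CCC(C)=CC(=O)[C@H]21 | intermediate
13 | (3R,3aR,8aS)-3-hydroxy-6,8a-dimethyl-3-(propan-2-yl)-2,3,3a,7,8,8a-hexahydroazulen-4(1H)-one (trans-fused, 4β-OH, 5α-H, 1β-CH3) | CC(C)[C@]1(O)CC[C@]2(C)CCC(C)=CC(=O)[C@H]21 | intermediate
14 | O4-trimethylsilyl 6,8-dienol trimethylsilyl ether of 13 | CC(C)[C@]1(O[Si](C)(C)C)CC[C@]2(C)CC=C(C)C=C(O[Si](C)(C)C)[C@H]21 | intermediate
15 | lithium 6,8-dienolate, O4-trimethylsilyl | CC(C)[C@]1(O[Si](C)(C)C)CC[C@]2(C)CC=C(C)C=C(O[Li])[C@H]21 | intermediate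
16 | O4-trimethylsilyl ether of 17 | CC(C)[C@]1(O[Si](C)(C)C)CC[C@]2(C)CC=C(C)CC(=O)[C@H]21 | intermediate
17 | (3R,3aR,8aR)-3-hydroxy-6,8a-dimethyl-3-(propan-2-yl)-2,3,3a,5,8,8a-hexahydroazulen-4(1H)-one | CC(C)[C@]1(O)CC[C@]2(C)CC=C(C)CC(=O)[C@H]21 | intermediate
18 | jaeschkeanadiol, (3R,3aS,4S,8aR)-6,8a-dimethyl-3-(propan-2-yl)-1,2,3,3a,4,5,8,8a-octahydroazulene-3,4-diol | CC(C)[C@]1(O)CC[C@]2(C)CC=C(C)C[C@H](O)[C@H]21 | intermediate
19 | 4-(benzyloxy)benzoic acid | O=C(O)c1ccc(OCc2ccccc2)cc1 | starting material
20 | O-benzylferutinin | CC(C)[C@]1(O)CC[C@]2(C)CC=C(C)C[C@H](OC(=O)c3ccc(OCc4ccccc4)cc3)[C@H]21 | intermediate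
21 | 8α,9α-epoxide of 20 | CC(C)[C@]1(O)CC[C@]2(C)C[C@@H]3O[C@]3(C)C[C@H](OC(=O)c4ccc(OCc5ccccc5)cc4)[C@H]21 | intermediate
22 | (3R,3aS,4S,6S,7S,8aR)-3,6,7-trihydroxy-6,8a-dimethyl-3-(propan-2-yl)decahydroazulen-4-yl 4-(benzyloxy)benzoate | CC(C)[C@]1(O)CC[C@]2(C)C[C@H](O)[C@@](C)(O)C[C@H](OC(=O)c3ccc(OCc4ccccc4)cc3)[C@H]21 | intermediate
23 | (3R,3aS,4S,6S,7S,8aR)-3,6,7-trihydroxy-6,8a-dimethyl-3-(propan-2-yl)decahydroazulen-4-yl 4-hydroxybenzoate | CC(C)[C@]1(O)CC[C@]2(C)C[C@H](O)[C@@](C)(O)C[C@H](OC(=O)c3ccc(O)cc3)[C@H]21 | target

**Total step count:** 13. **Longest linear sequence:** 12 (steps 1–4 and 6–13).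

**Steps most likely to fail**

1. **Step 6.**
   - Risks: The carbonyl-chelated alkyl group may pass too slowly from zinc to copper and on to the hindered, doubly substituted β-carbon. Enantioface discrimination may be poor. The enone regenerated on ring closure may take up a second alkyl group, or the aldolate may lose water. Closure may also stop at the cis fusion if the retro-aldol path is slow or the trans isomer is not favoured.
   - Fallback: It uses known reactions only, makes the two bonds one at a time, sets out from 8 and 6 and rejoins the route at 13.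
   - Nucleophile: Electrophilic ring opening of 8 with NBS gives 1-bromo-4-methylpentan-3-one F1. Ketalisation with ethylene glycol (pTsOH, water removal) gives 2-(2-bromoethyl)-2-(propan-2-yl)-1,3-dioxolane F2. Magnesium in THF below 25 °C then gives 2-[2-(propan-2-yl)-1,3-dioxolan-2-yl]ethylmagnesium bromide F3.
   - Bond C1–C2: Copper–NHC-catalysed enantioselective conjugate addition of alkyl Grignard reagents to β-methyl cyclic enones is established. Applied to 6 it should stop after one addition, because the enolate survives until work-up, and give (S)-3,6-dimethyl-6-{2-[2-(propan-2-yl)-1,3-dioxolan-2-yl]ethyl}cyclohept-2-en-1-one F4.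
   - Bond C4–C5: Mild aqueous acid frees (S)-3,6-dimethyl-6-(4-methyl-3-oxopentyl)cyclohept-2-en-1-one F5. A separate, reversible intramolecular aldol addition (KOH, MeOH, 0 °C to rt) then closes C4–C5 to 13. Fusion isomers can be separated and the unwanted one returned to the equilibration.

2. **Step 7** (together with the protonation in step 8).
   - Risks: Proton loss from the C8 methyl group may compete with loss from C9, and the double bond may slip back into conjugation at the protonation stage.
   - Fallback: It sets out from 13 and rejoins at 17. O4 is capped with the sturdier triethylsilyl group (TESOTf, 2,6-lutidine) to give the O4-triethylsilyl ether of 13 F6.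
   - Deconjugation: Excess KOtBu in tBuOH/THF converts F6 by direct thermodynamic deprotonation into the extended potassium 6,8-dienolate F7. This is run into cold aqueous AcOH, the classical deconjugation of steroidal enones, to give the O4-triethylsilyl ether of 17 F8. HF·pyridine in THF then removes the silyl group.

3. **Step 9.**
   - Risks: Exchange of the crowded tertiary O4–H onto boron may be too slow. Reduction then stalls, and slow return of the alkene into conjugation in the acidic medium takes over.
   - Fallback: It sets out from 17 and rejoins at 20. An external bulky hydride, LiBH(s-Bu)3 in THF at −78 °C, should attack the open α face (equatorial approach, away from the axial C1 methyl group) and give the 6β-alcohol 6-epi-jaeschkeanadiol F9. Mitsunobu esterification with 19 (PPh3, DIAD, toluene) then inverts C6 and installs the aroyl group in one operation.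

**Further compounds**
F1 | step 6 | 1-bromo-4-methylpentan-3-one | CC(C)C(=O)CCBr
F2 | step 6 | 2-(2-bromoethyl)-2-(propan-2-yl)-1,3-dioxolane | CC(C)C1(CCBr)OCCO1
F3 | step 6 | 2-[2-(propan-2-yl)-1,3-dioxolan-2-yl]ethylmagnesium bromide | CC(C)C1(CC[Mg]Br)OCCO1
F4 | step 6 | (S)-3,6-dimethyl-6-{2-[2-(propan-2-yl)-1,3-dioxolan-2-yl]ethyl}cyclohept-2-en-1-one | CC(C)C1(CC[C@]2(C)CCC(C)=CC(=O)C2)OCCO1
F5 | step 6 | (S)-3,6-dimethyl-6-(4-methyl-3-oxopentyl)cyclohept-2-en-1-one | CC(C)C(=O)CC[C@]1(C)CCC(C)=CC(=O)C1
F6 | step 7 | O4-triethylsilyl ether of 13 | CC(C)[C@]1(O[Si](CC)(CC)CC)CC[C@]2(C)CCC(C)=CC(=O)[C@H]21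
F7 | step 7 | potassium 6,8-dienolate, O4-triethylsilyl | CC(C)[C@]1(O[Si](CC)(CC)CC)CC[C@]2(C)CC=C(C)C=C([O-])[C@H]21.[K+]
F8 | step 7 | O4-triethylsilyl ether of 17 | CC(C)[C@]1(O[Si](CC)(CC)CC)CC[C@]2(C)CC=C(C)CC(=O)[C@H]21
F9 | step 9 | 6-epi-jaeschkeanadiol (6β-OH) | CC(C)[C@]1(O)CC[C@]2(C)CC=C(C)C[C@@H](O)[C@H]21
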